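**Plan**

Locants: flavanone rings A and C are unprimed, ring B is primed, the flavone chromenone is double-primed. The retrosynthesis removes five O-benzyl groups, then cuts C2–C1', then C4a''–C4'', C4''–C3'' and O1''–C2'' together, and last the biaryl bond C3'–C8''.
Enabling feature: the flavone pyranone ring (O1'', C2'' carrying the anisyl ring, C3'', C4'') is fused along C4a''–C8a'', directly beside the arylated C8''. With iodine on C4a'' and the only free hydroxyl on C8a'', ring closure can give only the 8-aryl flavone.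
Forward order: ring B is joined to the phloroglucinol ring by Suzuki coupling. The ortho-iodophenol is then prepared, and CO and 4-ethynylanisole close the pyranone ring.
The chlorine on C1' is then exchanged for boron, and the aryl group is added to C2 of 5,7-bis(benzyloxy)chromone, which brings in rings A and C ready-made.
Stereochemistry: the single stereocentre C2 (S) is set by the chiral pyridine-oxazoline palladium catalyst in that conjugate addition. Neutral hydrogenolysis ends the route without touching it.

Key step: step 6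

Assumption: the sense of induction of the ligand is carried over from its additions to 3-substituted cyclohexenones, which points to the (R)-ligand for 2S; if the sense proves reversed, the equally available (S)-ligand is used.
Assumption: the C3'–C8'' axis is treated as rotating freely on the laboratory time scale, since the target carries no axial descriptor.

**Step 1**
Reactants: 1 3,5-bis(benzyloxy)phenol
Product: 2 3,5-bis(benzyloxy)-2-iodophenol
Conditions: NIS (1.0 equiv), CH2Cl2, −20 to 0 °C, dark
Reagents that add atoms: N-iodosuccinimide, O=C1CCC(=O)N1I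
Why: Electrophilic aromatic iodination: in 3,5-dialkoxyphenols the two equivalent positions between OH and OR are less crowded than the position between the two OR groups and are favoured by hydrogen bonding of the phenol to the reagent in a non-polar solvent, so one equivalent of NIS should give the ortho-monoiodide.

**Step 2**
Reactants: 2 3,5-bis(benzyloxy)-2-iodophenol
Product: 3 1,5-bis(benzyloxy)-2-iodo-3-(methoxymethoxy)benzene
Conditions: MOMCl, i-Pr2NEt, CH2Cl2, 0 °C to rt
Reagents that add atoms: chloromethyl methyl ether, COCCl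
Why: Standard MOM protection (O-alkylation of a phenol with an α-chloro ether) removes the acidic proton, which as a phenoxide would slow oxidative addition in the next step, and the small acetal adds little bulk beside the iodide.

**Step 3**
Reactants: 3 1,5-bis(benzyloxy)-2-iodo-3-(methoxymethoxy)benzene; 4 [2-(benzyloxy)-5-chlorophenyl]boronic acid
Product: 5 2,2',4-tris(benzyloxy)-5'-chloro-6-(methoxymethoxy)biphenyl
Conditions: Pd(PPh3)4 (5 mol %), K2CO3, DMF/H2O (9:1), 90 °C
Reagents that add atoms: none
Why: Suzuki–Miyaura coupling forms C3'–C8''; aryl iodides flanked by two oxygen substituents are known to couple with ortho-alkoxyarylboronic acids under Pd(PPh3)4 and aqueous carbonate, and this catalyst does not insert into the electron-rich C–Cl bond carried by 4 and 5.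

**Step 4**
Reactants: 5 2,2',4-tris(benzyloxy)-5'-chloro-6-(methoxymethoxy)biphenyl
Product: 6 3,5-bis(benzyloxy)-2-[2-(benzyloxy)-5-chlorophenyl]phenol
Conditions: conc. HCl (cat.), MeOH/THF, 50 °C
Reagents that add atoms: none
Why: Acid-catalysed transacetalisation cleaves only the MOM acetal; methanol traps the formaldehyde unit as dimethoxymethane, which shields the electron-rich ring from hydroxymethylation, and the aryl benzyl ethers and the chloride are inert to dilute acid.

**Step 5**
Reactants: 6 3,5-bis(benzyloxy)-2-[2-(benzyloxy)-5-chlorophenyl]phenol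
Product: 7 3,5-bis(benzyloxy)-2-[2-(benzyloxy)-5-chlorophenyl]-6-iodophenol
Conditions: NIS (1.0 equiv), CH2Cl2, −20 to 0 °C, dark
Reagents that add atoms: N-iodosuccinimide, O=C1CCC(=O)N1I
Why: Electrophilic aromatic iodination ortho to the free phenol: the phloroglucinol-derived ring is far more activated than the chlorinated ring, and of its two open positions the one beside the small hydroxyl (future C4a'') is favoured on steric and hydrogen-bonding grounds over the one wedged between two benzyloxy groups, as in step 1 and as known for 2-hydroxy-4,6-dialkoxyaryl ketones.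

**Step 6**
Reactants: 7 3,5-bis(benzyloxy)-2-[2-(benzyloxy)-5-chlorophenyl]-6-iodophenol; 8 4-ethynylanisole; 9 carbon monoxide
Product: 12 5,7-bis(benzyloxy)-8-[2-(benzyloxy)-5-chlorophenyl]-4'-methoxyflavone, via ynone 10 (not isolated), via diethylamino enone 11 (not isolated)
Conditions: PdCl2(PPh3)2 (5 mol %), CO (20 bar), 8 (1.5 equiv), Et2NH, 110 °C, autoclave, no copper salt
Reagents that add atoms: diethylamine, CCNCC (its atoms are held only in intermediate 11 and leave again on ring closure)
Why: Zerovalent palladium, generated in the flask from PdCl2(PPh3)2, inserts into the C–I bond of 7, CO migrates in to give an aroylpalladium species, and transfer of the acetylide of 8 followed by reductive elimination gives ynone 10 (new bonds C4a''–C4'' and C4''–C3''). Diethylamine then adds to C2'' of 10 to give enaminone 11, and the C8a'' hydroxyl displaces the amine by addition–elimination (new bond O1''–C2''), so the pyranone ring closes in a net 6-endo sense and the 5-exo path to an aurone is avoided. This is the known carbonylative Sonogashira coupling–annulation of ortho-iodophenols with terminal arylacetylenes to flavones. Chemoselectivity rests on the much faster insertion of triphenylphosphine-ligated palladium into C–I than into the electron-rich C–Cl bond, while CO pressure and the absence of copper hold back direct alkynylation, which would end in a benzofuran. Regiochemistry is fixed by the substrate, because the only free hydroxyl sits on C8a'' between the iodinated C4a'' and the arylated C8'', so no 6-aryl isomer can arise. No stereocentre is created, and the hot amine medium is used before the base-sensitive C2 centre exists.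

**Step 7**
Reactants: 12 5,7-bis(benzyloxy)-8-[2-(benzyloxy)-5-chlorophenyl]-4'-methoxyflavone
Product: 13 {4-(benzyloxy)-3-[5,7-bis(benzyloxy)-2-(4-methoxyphenyl)-4-oxo-4H-chromen-8-yl]phenyl}boronic acid
Conditions: Pd(OAc)2 (2 mol %), XPhos (6 mol %), B2(OH)4 (3 equiv), KOAc (3 equiv), EtOH/THF, 80 °C; aqueous work-up
Reagents that add atoms: tetrahydroxydiboron, OB(O)B(O)O
Why: Miyaura-type borylation of an aryl chloride with tetrahydroxydiboron: the bulky, electron-rich XPhos ligand allows insertion into the deactivated C–Cl bond, KOAc is too weak a base to harm the flavone, and the free boronic acid needed next is obtained without a separate ester cleavage.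

**Step 8**
Reactants: 14 2,4,6-trihydroxyacetophenone
Product: 15 2,4-bis(benzyloxy)-6-hydroxyacetophenone
Conditions: BnBr (2.05 equiv), K2CO3, DMF, 60 °C
Reagents that add atoms: benzyl bromide, BrCc1ccccc1
Why: Selective Williamson etherification: once one ortho hydroxyl is benzylated, the remaining one is locked in a hydrogen bond to the ketone and is the least nucleophilic, so two equivalents of benzyl bromide should stop at the well-known dibenzyl ether.

**Step 9**
Reactants: 15 2,4-bis(benzyloxy)-6-hydroxyacetophenone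
Product: 17 5,7-bis(benzyloxy)-4H-chromen-4-one, via dimethylamino enone 16 (not isolated)
Conditions: Me2NCH(OMe)2, toluene, 100 °C; evaporate; then conc. HCl, CH2Cl2, 40 °C
Reagents that add atoms: N,N-dimethylformamide dimethyl acetal, COC(OC)N(C)C
Why: Classical enaminone route to 2,3-unsubstituted chromones: condensation of the methyl ketone with the formamide acetal supplies C2, and acid triggers addition–elimination of the phenol at that carbon with loss of dimethylamine.

**Step 10**
Reactants: 13 {4-(benzyloxy)-3-[5,7-bis(benzyloxy)-2-(4-methoxyphenyl)-4-oxo-4H-chromen-8-yl]phenyl}boronic acid; 17 5,7-bis(benzyloxy)-4H-chromen-4-one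
Product: 18 (2S)-5,7-bis(benzyloxy)-2-{4-(benzyloxy)-3-[5,7-bis(benzyloxy)-2-(4-methoxyphenyl)-4-oxo-4H-chromen-8-yl]phenyl}chroman-4-one
Conditions: Pd(OCOCF3)2 (10 mol %), (R)-4-tert-butyl-2-(pyridin-2-yl)-4,5-dihydrooxazole [(R)-t-BuPyOx, 12 mol %], NH4PF6 (30 mol %), H2O (5 equiv), 17 (2 equiv), ClCH2CH2Cl, 60 °C
Reagents that add atoms: none
Why: Asymmetric palladium-catalysed conjugate addition of an arylboronic acid to a chromone: transmetalation to the cationic divalent palladium–PyOx complex, enantiodetermining migratory insertion of C2=C3 of 17 and protonolysis of the palladium enolate by water form C2–C1', the tert-butyl group of the (R)-ligand leaving only the Re face of C2 open and so setting 2S, while the base-free medium prevents retro-oxa-Michael racemisation and the 2-aryl-substituted pyranone inside 13 is too hindered to act as an acceptor.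

**Step 11**
Reactants: 18 (2S)-5,7-bis(benzyloxy)-2-{4-(benzyloxy)-3-[5,7-bis(benzyloxy)-2-(4-methoxyphenyl)-4-oxo-4H-chromen-8-yl]phenyl}chroman-4-one
Product: 19 (2S)-2,3-dihydropodocarpusflavone A
Conditions: H2 (1 atm), Pd/C (10 wt %), THF/MeOH, rt, stopped at full debenzylation
Reagents that add atoms: none
Why: Catalytic hydrogenolysis of the five aryl benzyl ethers under neutral conditions at room temperature is faster than reduction of the conjugated C2''=C3'' bond or cleavage of the C2–O1 bond, spares the methyl ether, and offers neither acid nor base to open ring C, so the 2S configuration is kept.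

**Compound list**

1 | 3,5-bis(benzyloxy)phenol | Oc1cc(OCc2ccccc2)cc(OCc2ccccc2)c1 | starting material
2 | 3,5-bis(benzyloxy)-2-iodophenol | Oc1cc(OCc2ccccc2)cc(OCc2ccccc2)c1I | intermediate
3 | 1,5-bis(benzyloxy)-2-iodo-3-(methoxymethoxy)benzene | COCOc1cc(OCc2ccccc2)cc(OCc2ccccc2)c1I | intermediate
4 | [2-(benzyloxy)-5-chlorophenyl]boronic acid | OB(O)c1cc(Cl)ccc1OCc1ccccc1 | starting material
5 | 2,2',4-tris(benzyloxy)-5'-chloro-6-(methoxymethoxy)biphenyl | COCOc1cc(OCc2ccccc2)cc(OCc2ccccc2)c1-c1cc(Cl)ccc1OCc1ccccc1 | intermediate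
6 | 3,5-bis(benzyloxy)-2-[2-(benzyloxy)-5-chlorophenyl]phenol | Oc1cc(OCc2ccccc2)cc(OCc2ccccc2)c1-c1cc(Cl)ccc1OCc1ccccc1 | intermediate
7 | 3,5-bis(benzyloxy)-2-[2-(benzyloxy)-5-chlorophenyl]-6-iodophenol | Oc1c(I)c(OCc2ccccc2)cc(OCc2ccccc2)c1-c1cc(Cl)ccc1OCc1ccccc1 | intermediate
8 | 4-ethynylanisole | COc1ccc(C#C)cc1 | starting material
9 | carbon monoxide | [C-]#[O+] | starting material
10 | 1-{4,6-bis(benzyloxy)-3-[2-(benzyloxy)-5-chlorophenyl]-2-hydroxyphenyl}-3-(4-methoxyphenyl)prop-2-yn-1-one | COc1ccc(C#CC(=O)c2c(O)c(-c3cc(Cl)ccc3OCc3ccccc3)c(OCc3ccccc3)cc2OCc2ccccc2)cc1 | intermediate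
11 | (E)-1-{4,6-bis(benzyloxy)-3-[2-(benzyloxy)-5-chlorophenyl]-2-hydroxyphenyl}-3-(diethylamino)-3-(4-methoxyphenyl)prop-2-en-1-one | CCN(CC)/C(c1ccc(OC)cc1)=C/C(=O)c1c(O)c(-c2cc(Cl)ccc2OCc2ccccc2)c(OCc2ccccc2)cc1OCc1ccccc1 | intermediate
12 | 5,7-bis(benzyloxy)-8-[2-(benzyloxy)-5-chlorophenyl]-4'-methoxyflavone | COc1ccc(-c2cc(=O)c3c(OCc4ccccc4)cc(OCc4ccccc4)c(-c4cc(Cl)ccc4OCc4ccccc4)c3o2)cc1 | intermediate
13 | {4-(benzyloxy)-3-[5,7-bis(benzyloxy)-2-(4-methoxyphenyl)-4-oxo-4H-chromen-8-yl]phenyl}boronic acid | COc1ccc(-c2cc(=O)c3c(OCc4ccccc4)cc(OCc4ccccc4)c(-c4cc(B(O)O)ccc4OCc4ccccc4)c3o2)cc1 | intermediate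
14 | 2,4,6-trihydroxyacetophenone | CC(=O)c1c(O)cc(O)cc1O | starting material
15 | 2,4-bis(benzyloxy)-6-hydroxyacetophenone | CC(=O)c1c(O)cc(OCc2ccccc2)cc1OCc1ccccc1 | intermediate
16 | (E)-1-[2,4-bis(benzyloxy)-6-hydroxyphenyl]-3-(dimethylamino)prop-2-en-1-one | CN(C)/C=C/C(=O)c1c(O)cc(OCc2ccccc2)cc1OCc1ccccc1 | intermediate
17 | 5,7-bis(benzyloxy)-4H-chromen-4-one | O=c1ccoc2cc(OCc3ccccc3)cc(OCc3ccccc3)c12 | intermediate
18 | (2S)-5,7-bis(benzyloxy)-2-{4-(benzyloxy)-3-[5,7-bis(benzyloxy)-2-(4-methoxyphenyl)-4-oxo-4H-chromen-8-yl]phenyl}chroman-4-one | COc1ccc(-c2cc(=O)c3c(OCc4ccccc4)cc(OCc4ccccc4)c(-c4cc([C@@H]5CC(=O)c6c(OCc7ccccc7)cc(OCc7ccccc7)cc6O5)ccc4OCc4ccccc4)c3o2)cc1 | intermediate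
19 | (2S)-2,3-dihydropodocarpusflavone A | COc1ccc(-c2cc(=O)c3c(O)cc(O)c(-c4cc([C@@H]5CC(=O)c6c(O)cc(O)cc6O5)ccc4O)c3o2)cc1 | target

**Step count**

Total step count: 11.
Longest linear sequence: 9 steps (steps 1 to 7, 10 and 11, from compound 1). Steps 8 and 9 form the two-step side branch.

**Steps most likely to fail**

**Step 10.** Migratory insertion into the electron-rich, 5-alkoxylated chromone may be slow enough for protodeboronation of the valuable boronic acid to take over. Facial selectivity may also erode with a para-alkoxy aryl group.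

The fallback builds ring C from a chalcone and takes the configuration from a separation instead of a catalyst. It sets out from 12 and returns at 18.
- Chloride 12 is vinylated with potassium vinyltrifluoroborate (Pd(OAc)2, XPhos, K2CO3, THF/H2O, 85 °C) to the styrene 5,7-bis(benzyloxy)-8-[2-(benzyloxy)-5-vinylphenyl]-4'-methoxyflavone F1.
- Lemieux–Johnson cleavage (OsO4 cat., NaIO4, 2,6-lutidine, dioxane/H2O) gives 4-(benzyloxy)-3-[5,7-bis(benzyloxy)-2-(4-methoxyphenyl)-4-oxo-4H-chromen-8-yl]benzaldehyde F2.
- Claisen–Schmidt condensation of this aldehyde with acetophenone 15 (KOH, EtOH/THF, rt) gives the (E)-2'-hydroxychalcone F3.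
- Sodium acetate in refluxing ethanol closes ring C by oxa-Michael addition to the racemic pentabenzyl ether F4.
- Preparative HPLC on a chiral stationary phase separates 18 from the (2R)-pentabenzyl ether F5, which can be racemised under the same acetate conditions and resubmitted.

**Step 6.** Oxidative addition into the electron-rich C–I bond, flanked on both sides, may be slow. Reductive loss of iodine, capture of the aroylpalladium species by diethylamine, or CO-free alkynylation followed by five-membered ring closure could then compete.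

The fallback forms the same three bonds one at a time by polar chemistry. It sets out from 6 and returns at 10, hence at 12.
- Magnesium-mediated, strictly ortho-selective formylation of phenol 6 (MgCl2, Et3N, paraformaldehyde, MeCN, reflux; Casnati–Skattebøl reaction) gives 4,6-bis(benzyloxy)-3-[2-(benzyloxy)-5-chlorophenyl]-2-hydroxybenzaldehyde F6.
- Alkyne 8 is deprotonated (n-BuLi, THF, −78 °C) to lithium (4-methoxyphenyl)acetylide F7.
- Two equivalents of this acetylide add to the aldehyde to give, after an NH4Cl quench, the racemic propargylic alcohol F8.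
- The crude alcohol is oxidised with MnO2 in CH2Cl2 to ynone 10.
- Warming 10 with diethylamine in ethanol closes the ring through 11 to 12.

**Step 5.** The iodinating agent may attack the position para to the hydroxyl, between the two benzyloxy groups, or a second iodination may occur.

The fallback replaces electrophilic substitution by coordination-directed deprotonation. It sets out from 5 and returns at 7.
- The MOM ether 5 is treated with n-BuLi (THF, −20 to 0 °C). The acetal oxygen guides the base to its only free ortho position and gives the aryllithium F9.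
- Quenching with I2 at −78 °C gives 2,2',4-tris(benzyloxy)-5'-chloro-5-iodo-6-(methoxymethoxy)biphenyl F10.
- The acid methanolysis of step 4 then releases 7.

**Further compounds**

F1 | step 10 | 5,7-bis(benzyloxy)-8-[2-(benzyloxy)-5-vinylphenyl]-4'-methoxyflavone | COc1ccc(-c2cc(=O)c3c(OCc4ccccc4)cc(OCc4ccccc4)c(-c4cc(C=C)ccc4OCc4ccccc4)c3o2)cc1
F2 | step 10 | 4-(benzyloxy)-3-[5,7-bis(benzyloxy)-2-(4-methoxyphenyl)-4-oxo-4H-chromen-8-yl]benzaldehyde | COc1ccc(-c2cc(=O)c3c(OCc4ccccc4)cc(OCc4ccccc4)c(-c4cc(C=O)ccc4OCc4ccccc4)c3o2)cc1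
F3 | step 10 | (E)-1-[2,4-bis(benzyloxy)-6-hydroxyphenyl]-3-{4-(benzyloxy)-3-[5,7-bis(benzyloxy)-2-(4-methoxyphenyl)-4-oxo-4H-chromen-8-yl]phenyl}prop-2-en-1-one | COc1ccc(-c2cc(=O)c3c(OCc4ccccc4)cc(OCc4ccccc4)c(-c4cc(/C=C/C(=O)c5c(O)cc(OCc6ccccc6)cc5OCc5ccccc5)ccc4OCc4ccccc4)c3o2)cc1
F4 | step 10 | racemic 5,7-bis(benzyloxy)-2-{4-(benzyloxy)-3-[5,7-bis(benzyloxy)-2-(4-methoxyphenyl)-4-oxo-4H-chromen-8-yl]phenyl}chroman-4-one | COc1ccc(-c2cc(=O)c3c(OCc4ccccc4)cc(OCc4ccccc4)c(-c4cc(C5CC(=O)c6c(OCc7ccccc7)cc(OCc7ccccc7)cc6O5)ccc4OCc4ccccc4)c3o2)cc1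
F5 | step 10 | (2R)-5,7-bis(benzyloxy)-2-{4-(benzyloxy)-3-[5,7-bis(benzyloxy)-2-(4-methoxyphenyl)-4-oxo-4H-chromen-8-yl]phenyl}chroman-4-one | COc1ccc(-c2cc(=O)c3c(OCc4ccccc4)cc(OCc4ccccc4)c(-c4cc([C@H]5CC(=O)c6c(OCc7ccccc7)cc(OCc7ccccc7)cc6O5)ccc4OCc4ccccc4)c3o2)cc1
F6 | step 6 | 4,6-bis(benzyloxy)-3-[2-(benzyloxy)-5-chlorophenyl]-2-hydroxybenzaldehyde | O=Cc1c(O)c(-c2cc(Cl)ccc2OCc2ccccc2)c(OCc2ccccc2)cc1OCc1ccccc1
F7 | step 6 | lithium (4-methoxyphenyl)acetylide | [Li]C#Cc1ccc(OC)cc1
F8 | step 6 | racemic 1-{4,6-bis(benzyloxy)-3-[2-(benzyloxy)-5-chlorophenyl]-2-hydroxyphenyl}-3-(4-methoxyphenyl)prop-2-yn-1-ol | COc1ccc(C#CC(O)c2c(O)c(-c3cc(Cl)ccc3OCc3ccccc3)c(OCc3ccccc3)cc2OCc2ccccc2)cc1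
F9 | step 5 | {2',4,6-tris(benzyloxy)-5'-chloro-2-(methoxymethoxy)biphenyl-3-yl}lithium | COCOc1c([Li])c(OCc2ccccc2)cc(OCc2ccccc2)c1-c1cc(Cl)ccc1OCc1ccccc1
F10 | step 5 | 2,2',4-tris(benzyloxy)-5'-chloro-5-iodo-6-(methoxymethoxy)biphenyl | COCOc1c(I)c(OCc2ccccc2)cc(OCc2ccccc2)c1-c1cc(Cl)ccc1OCc1ccccc1
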